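Everything rests on cutting the O1–C2 bond of the dihydrofuran ring. Seen as the hydrate of an isopropenyl group, the C2 side chain makes C2 an allylic carbon, and O1 is the oxygen of the C7a phenol that is hydrogen-bonded to the C7 ketone. A single palladium-catalysed asymmetric allylic etherification therefore closes the five-membered ring and sets the only stereocentre, C2 (S). Its precursor is a phloretin-derived dihydrochalcone with the free chelated phenol, an (E)-3-methyl-4-(methoxycarbonyloxy)but-2-enyl chain on the adjacent ring carbon and TIPS ethers on the other two phenols. Hydration of the isopropenyl group, Saegusa dehydrogenation and desilylation complete the chalcone.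

Key step: step 8

Remark: benzofuran numbering is used for the target (O1, C2, C3, C3a, C4 to C7, C7a) and TIPS = triisopropylsilyl; the (S,S) enantiomer of the DACH-phenyl ligand is assumed to give 2S (its mirror image is taken if a trial run shows the opposite sense), and TIPS is chosen over TBS because an aryl silyl ether para to a ketone is base-labile and its loss in step 8 would free the second oxygen next to the side chain.

Step 1
Reactants: 1 phloretin
Product: 2 1-[2,6-dihydroxy-4-(triisopropylsilyloxy)phenyl]-3-[4-(triisopropylsilyloxy)phenyl]propan-1-one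
Conditions: TIPSCl (2.1 equiv), imidazole (4 equiv), DMF, 0 °C
Reagents that add atoms: triisopropylsilyl chloride, CC(C)[Si](Cl)(C(C)C)C(C)C
Why: Regioselective O-silylation, in which the para phenol of ring A and the phenol of ring B are unhindered and not hydrogen-bonded, whereas the two phenols ortho to the ketone are shielded by the acyl group and tied up in hydrogen bonding, so the bulky silyl chloride should stop after two silylations.

Step 2
Reactants: 2 1-[2,6-dihydroxy-4-(triisopropylsilyloxy)phenyl]-3-[4-(triisopropylsilyloxy)phenyl]propan-1-one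
Product: 3 1-[2-hydroxy-6-methoxy-4-(triisopropylsilyloxy)phenyl]-3-[4-(triisopropylsilyloxy)phenyl]propan-1-one
Conditions: Me2SO4 (1.05 equiv), K2CO3, acetone, rt
Reagents that add atoms: dimethyl sulfate, COS(=O)(=O)OC
Why: Williamson O-methylation with a hard methylating agent, in which the two ortho phenols are equivalent and, once one is methylated, the other is locked in a strong hydrogen bond to the ketone and reacts far more slowly, so the reaction should stop at the mono-ether.

Step 3
Reactants: 3 1-[2-hydroxy-6-methoxy-4-(triisopropylsilyloxy)phenyl]-3-[4-(triisopropylsilyloxy)phenyl]propan-1-one; 4 allyl bromide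
Product: 5 1-[2-allyloxy-6-methoxy-4-(triisopropylsilyloxy)phenyl]-3-[4-(triisopropylsilyloxy)phenyl]propan-1-one
Conditions: allyl bromide (1.5 equiv), K2CO3, acetone, reflux
Reagents that add atoms: allyl bromide (4), C=CCBr
Why: Williamson etherification, in which the unhindered and reactive allyl bromide alkylates even the chelated phenoxide on heating while aryl TIPS ethers tolerate anhydrous K2CO3 in acetone.

Step 4
Reactants: 5 1-[2-allyloxy-6-methoxy-4-(triisopropylsilyloxy)phenyl]-3-[4-(triisopropylsilyloxy)phenyl]propan-1-one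
Product: 6 1-[3-allyl-2-hydroxy-6-methoxy-4-(triisopropylsilyloxy)phenyl]-3-[4-(triisopropylsilyloxy)phenyl]propan-1-one
Conditions: PhNEt2, 190 °C, sealed tube
Reagents that add atoms: none
Why: Aromatic Claisen rearrangement, in which the [3,3] shift can end productively only at the one free ortho carbon (the other carries the acyl group) and tautomerisation restores the chelated phenol next to the new allyl group, the silyl ethers and the ketone being thermally inert.

Step 5
Reactants: 6 1-[3-allyl-2-hydroxy-6-methoxy-4-(triisopropylsilyloxy)phenyl]-3-[4-(triisopropylsilyloxy)phenyl]propan-1-one; 7 methacrolein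
Product: 8 1-{2-hydroxy-6-methoxy-3-[(E)-3-methyl-4-oxobut-2-enyl]-4-(triisopropylsilyloxy)phenyl}-3-[4-(triisopropylsilyloxy)phenyl]propan-1-one
Conditions: methacrolein (10 equiv), second-generation Hoveyda–Grubbs catalyst (H2IMes)Cl2Ru=CH(C6H4-2-OiPr) (5 mol %), 1,4-benzoquinone (10 mol %), CH2Cl2, 40 °C
Reagents that add atoms: methacrolein (7), CC(=C)C=O
Why: Olefin cross-metathesis, in which the terminal allyl olefin couples with methacrolein, an electron-poor 1,1-disubstituted partner that does not homodimerise, the trisubstituted enal forms as the thermodynamically preferred E isomer, and benzoquinone suppresses ruthenium hydride migration of the allyl double bond.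

Step 6
Reactants: 8 1-{2-hydroxy-6-methoxy-3-[(E)-3-methyl-4-oxobut-2-enyl]-4-(triisopropylsilyloxy)phenyl}-3-[4-(triisopropylsilyloxy)phenyl]propan-1-one
Product: 9 1-{2-hydroxy-3-[(E)-4-hydroxy-3-methylbut-2-enyl]-6-methoxy-4-(triisopropylsilyloxy)phenyl}-3-[4-(triisopropylsilyloxy)phenyl]propan-1-one
Conditions: NaBH4, CeCl3·7H2O, MeOH, −40 °C
Reagents that add atoms: none
Why: Luche 1,2-reduction, in which the enal is far more electrophilic than the doubly ortho-substituted aryl ketone (further deactivated by its chelated phenol), so only the aldehyde should be reduced and the E geometry is kept.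

Step 7
Reactants: 9 1-{2-hydroxy-3-[(E)-4-hydroxy-3-methylbut-2-enyl]-6-methoxy-4-(triisopropylsilyloxy)phenyl}-3-[4-(triisopropylsilyloxy)phenyl]propan-1-one; 10 methyl chloroformate
Product: 11 (E)-4-{2-hydroxy-4-methoxy-6-(triisopropylsilyloxy)-3-[3-(4-(triisopropylsilyloxy)phenyl)propanoyl]phenyl}-2-methylbut-2-enyl methyl carbonate
Conditions: ClCO2Me (1.1 equiv), pyridine, CH2Cl2, −20 to 0 °C
Reagents that add atoms: methyl chloroformate (10), COC(Cl)=O
Why: Chemoselective O-acylation, in which the primary allylic alcohol reacts with the chloroformate much faster than the phenol, which is hydrogen-bonded to the ketone and flanked by two ortho substituents.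

Step 8
Reactants: 11 (E)-4-{2-hydroxy-4-methoxy-6-(triisopropylsilyloxy)-3-[3-(4-(triisopropylsilyloxy)phenyl)propanoyl]phenyl}-2-methylbut-2-enyl methyl carbonate
Product: 12 1-[(2S)-6-methoxy-2-(prop-1-en-2-yl)-4-(triisopropylsilyloxy)-2,3-dihydrobenzofuran-7-yl]-3-[4-(triisopropylsilyloxy)phenyl]propan-1-one
Conditions: Pd2(dba)3·CHCl3 (2.5 mol %), (S,S)-DACH-phenyl ligand N,N'-[(1S,2S)-cyclohexane-1,2-diyl]bis[2-(diphenylphosphanyl)benzamide] (7.5 mol %), AcOH (1 equiv), CH2Cl2, rt
Reagents that add atoms: none
Why: Zerovalent palladium carrying the C2-symmetric bisphosphine ionises the allylic carbonate with loss of CO2 and methoxide to a π-allyl complex whose termini are the primary CH2 and the carbon next to the benzylic CH2, and the C7a phenoxide (the phenol being deprotonated by the methoxide) adds to the latter on the face opposite palladium to form O1–C2. The closest known reaction type is the intramolecular palladium-catalysed asymmetric allylic alkylation of phenols, established for 2-vinylchromans and for 2-isopropenyl-2,3-dihydrobenzofurans from this same kind of (E)-2-methylbut-2-enyl carbonate. The dihydrofuran ring closes in a 5-exo mode, since attack at the primary terminus would demand a seven-membered ring. C2 is set by catalyst control: the two diastereomeric π-allyl complexes interconvert by π–σ–π slippage through the unsubstituted CH2 terminus, AcOH slows ring closure enough for this equilibration, and the chiral pocket of the ligand lets one of them cyclise faster, the uniform E geometry ensuring a single syn allyl isomer. Chemoselectivity for O1 is needed because two oxygens flank the side chain, and it is secured by the robust TIPS ether on the C4 oxygen, which leaves the C7a phenol as the only free nucleophile, the ketone α-CH2 being too weakly acidic to compete.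

Step 9
Reactants: 12 1-[(2S)-6-methoxy-2-(prop-1-en-2-yl)-4-(triisopropylsilyloxy)-2,3-dihydrobenzofuran-7-yl]-3-[4-(triisopropylsilyloxy)phenyl]propan-1-one
Product: 13 1-[(2S)-2-(2-hydroxypropan-2-yl)-6-methoxy-4-(triisopropylsilyloxy)-2,3-dihydrobenzofuran-7-yl]-3-[4-(triisopropylsilyloxy)phenyl]propan-1-one
Conditions: Co(acac)2 (20 mol %), PhSiH3 (2 equiv), O2 (1 atm), THF, rt
Reagents that add atoms: dioxygen, O=O
Why: Mukaiyama hydration, in which hydrogen atom transfer from a cobalt hydride to the 1,1-disubstituted alkene gives the tertiary radical that is trapped by O2 and reduced to the Markovnikov tertiary alcohol, while C2 is not part of the radical and keeps its configuration and the ketone and silyl ethers are inert.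

Step 10
Reactants: 13 1-[(2S)-2-(2-hydroxypropan-2-yl)-6-methoxy-4-(triisopropylsilyloxy)-2,3-dihydrobenzofuran-7-yl]-3-[4-(triisopropylsilyloxy)phenyl]propan-1-one
Product: 15 (E)-1-[(2S)-6-methoxy-4-(triisopropylsilyloxy)-2-(2-trimethylsilyloxypropan-2-yl)-2,3-dihydrobenzofuran-7-yl]-3-[4-(triisopropylsilyloxy)phenyl]prop-2-en-1-one, via bis-TMS enol ether 14 (not isolated)
Conditions: TMSOTf (2.5 equiv), Et3N, CH2Cl2, 0 °C; solvent exchange to MeCN; Pd(OAc)2 (1.1 equiv), rt
Reagents that add atoms: trimethylsilyl trifluoromethanesulfonate, C[Si](C)(C)OS(=O)(=O)C(F)(F)F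
Why: Saegusa–Ito oxidation, in which soft enolisation gives the only possible silyl enol ether (and caps the tertiary alcohol as its TMS ether), Pd(OAc)2 turns it into a palladium enolate, and β-hydride elimination gives the conjugated E-enone, C2 carrying no acidic hydrogen.

Step 11
Reactants: 15 (E)-1-[(2S)-6-methoxy-4-(triisopropylsilyloxy)-2-(2-trimethylsilyloxypropan-2-yl)-2,3-dihydrobenzofuran-7-yl]-3-[4-(triisopropylsilyloxy)phenyl]prop-2-en-1-one
Product: 16 (E)-1-[(2S)-4-hydroxy-2-(2-hydroxypropan-2-yl)-6-methoxy-2,3-dihydrobenzofuran-7-yl]-3-(4-hydroxyphenyl)prop-2-en-1-one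
Conditions: Bu4NF (3.5 equiv), AcOH (3.5 equiv), THF, 0 °C to rt
Reagents that add atoms: none
Why: Fluoride-mediated desilylation, in which the two aryl TIPS ethers and the tertiary TMS ether are cleaved under AcOH-buffered conditions and the chalcone cannot close to a flavanone because both oxygens ortho to the acyl group are etherified.

Compound list
1 | phloretin, 3-(4-hydroxyphenyl)-1-(2,4,6-trihydroxyphenyl)propan-1-one | O=C(CCc1ccc(O)cc1)c1c(O)cc(O)cc1O | starting material
2 | 1-[2,6-dihydroxy-4-(triisopropylsilyloxy)phenyl]-3-[4-(triisopropylsilyloxy)phenyl]propan-1-one | O=C(CCc1ccc(O[Si](C(C)C)(C(C)C)C(C)C)cc1)c1c(O)cc(O[Si](C(C)C)(C(C)C)C(C)C)cc1O | intermediate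
3 | 1-[2-hydroxy-6-methoxy-4-(triisopropylsilyloxy)phenyl]-3-[4-(triisopropylsilyloxy)phenyl]propan-1-one | COc1cc(O[Si](C(C)C)(C(C)C)C(C)C)cc(O)c1C(=O)CCc1ccc(O[Si](C(C)C)(C(C)C)C(C)C)cc1 | intermediate
4 | allyl bromide | C=CCBr | starting material
5 | 1-[2-allyloxy-6-methoxy-4-(triisopropylsilyloxy)phenyl]-3-[4-(triisopropylsilyloxy)phenyl]propan-1-one | COc1cc(O[Si](C(C)C)(C(C)C)C(C)C)cc(OCC=C)c1C(=O)CCc1ccc(O[Si](C(C)C)(C(C)C)C(C)C)cc1 | intermediate
6 | 1-[3-allyl-2-hydroxy-6-methoxy-4-(triisopropylsilyloxy)phenyl]-3-[4-(triisopropylsilyloxy)phenyl]propan-1-one | COc1cc(O[Si](C(C)C)(C(C)C)C(C)C)c(CC=C)c(O)c1C(=O)CCc1ccc(O[Si](C(C)C)(C(C)C)C(C)C)cc1 | intermediate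
7 | methacrolein, 2-methylprop-2-enal | CC(=C)C=O | starting material
8 | 1-{2-hydroxy-6-methoxy-3-[(E)-3-methyl-4-oxobut-2-enyl]-4-(triisopropylsilyloxy)phenyl}-3-[4-(triisopropylsilyloxy)phenyl]propan-1-one | COc1cc(O[Si](C(C)C)(C(C)C)C(C)C)c(C/C=C(\C)C=O)c(O)c1C(=O)CCc1ccc(O[Si](C(C)C)(C(C)C)C(C)C)cc1 | intermediate
9 | 1-{2-hydroxy-3-[(E)-4-hydroxy-3-methylbut-2-enyl]-6-methoxy-4-(triisopropylsilyloxy)phenyl}-3-[4-(triisopropylsilyloxy)phenyl]propan-1-one | COc1cc(O[Si](C(C)C)(C(C)C)C(C)C)c(C/C=C(\C)CO)c(O)c1C(=O)CCc1ccc(O[Si](C(C)C)(C(C)C)C(C)C)cc1 | intermediate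
10 | methyl chloroformate | COC(Cl)=O | starting material
11 | (E)-4-{2-hydroxy-4-methoxy-6-(triisopropylsilyloxy)-3-[3-(4-(triisopropylsilyloxy)phenyl)propanoyl]phenyl}-2-methylbut-2-enyl methyl carbonate (key-step precursor) | COc1cc(O[Si](C(C)C)(C(C)C)C(C)C)c(C/C=C(\C)COC(=O)OC)c(O)c1C(=O)CCc1ccc(O[Si](C(C)C)(C(C)C)C(C)C)cc1 | intermediate
12 | 1-[(2S)-6-methoxy-2-(prop-1-en-2-yl)-4-(triisopropylsilyloxy)-2,3-dihydrobenzofuran-7-yl]-3-[4-(triisopropylsilyloxy)phenyl]propan-1-one (key-step product) | COc1cc(O[Si](C(C)C)(C(C)C)C(C)C)c2c(c1C(=O)CCc1ccc(O[Si](C(C)C)(C(C)C)C(C)C)cc1)O[C@H](C(C)=C)C2 | intermediate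
13 | 1-[(2S)-2-(2-hydroxypropan-2-yl)-6-methoxy-4-(triisopropylsilyloxy)-2,3-dihydrobenzofuran-7-yl]-3-[4-(triisopropylsilyloxy)phenyl]propan-1-one | COc1cc(O[Si](C(C)C)(C(C)C)C(C)C)c2c(c1C(=O)CCc1ccc(O[Si](C(C)C)(C(C)C)C(C)C)cc1)O[C@H](C(C)(C)O)C2 | intermediate
14 | (Z)-trimethylsilyl enol ether of 13 with the tertiary alcohol as its trimethylsilyl ether, (2S) (not isolated) | COc1cc(O[Si](C(C)C)(C(C)C)C(C)C)c2c(c1/C(O[Si](C)(C)C)=C/Cc1ccc(O[Si](C(C)C)(C(C)C)C(C)C)cc1)O[C@H](C(C)(C)O[Si](C)(C)C)C2 | intermediate
15 | (E)-1-[(2S)-6-methoxy-4-(triisopropylsilyloxy)-2-(2-trimethylsilyloxypropan-2-yl)-2,3-dihydrobenzofuran-7-yl]-3-[4-(triisopropylsilyloxy)phenyl]prop-2-en-1-one | COc1cc(O[Si](C(C)C)(C(C)C)C(C)C)c2c(c1C(=O)/C=C/c1ccc(O[Si](C(C)C)(C(C)C)C(C)C)cc1)O[C@H](C(C)(C)O[Si](C)(C)C)C2 | intermediate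
16 | (E)-1-[(2S)-4-hydroxy-2-(2-hydroxypropan-2-yl)-6-methoxy-2,3-dihydrobenzofuran-7-yl]-3-(4-hydroxyphenyl)prop-2-en-1-one (CNP0103650.1) | COc1cc(O)c2c(c1C(=O)/C=C/c1ccc(O)cc1)O[C@H](C(C)(C)O)C2 | target

Total step count: 11
Longest linear sequence: 11 steps (1 to 16)

Steps most likely to fail

Step 8. Ring closure may outrun the interconversion of the two diastereomeric π-allyl complexes, or zerovalent palladium may re-ionise the allyl aryl ether once formed; either process lowers the enantiomeric purity at C2. Cleavage of the C4 silyl ether by the alkoxide released would also let the wrong oxygen close the ring. The fallback replaces allylic substitution by reagent-controlled epoxidation and sets out from 6. Cross-metathesis of 6 with 2-methylbut-2-ene (second-generation Grubbs catalyst, (H2IMes)(PCy3)Cl2Ru=CHPh) should give the prenyl phenol F1. Shi epoxidation with the D-fructose-derived ketone 1,2:4,5-di-O-isopropylidene-β-D-erythro-2,3-hexodiulo-2,6-pyranose (Oxone, 2KHSO5·KHSO4·K2SO4, K2CO3 buffer, MeCN/dimethoxymethane/H2O, 0 °C) is expected to give the (R)-epoxide F2. Under the basic buffer, or on brief treatment with K2CO3, the neighbouring phenoxide should open it at the secondary carbon with inversion (5-exo, SN2). This gives the (S)-configured tertiary alcohol 13 directly, and the route is rejoined at 13.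

Step 10. Enolisation of the twisted, doubly ortho-substituted aryl ketone may be sluggish, the silyl enol ether may hydrolyse back to the ketone during the solvent change, or palladium metal may precipitate before the oxidation is complete. The fallback is a selenoxide elimination and sets out from 13. Deprotonation with LiN(iPr)2 (2.2 equiv, THF, −78 °C) and trapping with PhSeBr should give the α-phenylselanyl ketone F3 (epimers at the selenium-bearing carbon). Oxidation with H2O2/pyridine in CH2Cl2 at 0 °C and syn-elimination of the selenoxide should give the E-enone with free tertiary alcohol F4. Bu4NF/AcOH in THF then removes the two TIPS groups and gives 16, where the route is rejoined.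

Step 5. Ruthenium hydride species may move the allyl double bond into conjugation with the arene, and self-metathesis of the allyl arene may consume material, so that conversion to the enal stays low. The fallback is oxidative cleavage followed by Wittig olefination and sets out from 6. OsO4 (cat.)/NaIO4 with 2,6-lutidine in dioxane/H2O should cleave the terminal alkene to the arylacetaldehyde F5 (possibly present as its cyclic hemiacetal with the neighbouring phenol). The stabilised ylide Ph3P=C(CH3)CHO in toluene at 80 °C should then give the E-enal 8, where the route is rejoined.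

Further compounds
F1 | step 8 | 1-[2-hydroxy-6-methoxy-3-(3-methylbut-2-enyl)-4-(triisopropylsilyloxy)phenyl]-3-[4-(triisopropylsilyloxy)phenyl]propan-1-one | COc1cc(O[Si](C(C)C)(C(C)C)C(C)C)c(CC=C(C)C)c(O)c1C(=O)CCc1ccc(O[Si](C(C)C)(C(C)C)C(C)C)cc1
F2 | step 8 | 1-{3-[((2R)-3,3-dimethyloxiran-2-yl)methyl]-2-hydroxy-6-methoxy-4-(triisopropylsilyloxy)phenyl}-3-[4-(triisopropylsilyloxy)phenyl]propan-1-one | COc1cc(O[Si](C(C)C)(C(C)C)C(C)C)c(C[C@H]2OC2(C)C)c(O)c1C(=O)CCc1ccc(O[Si](C(C)C)(C(C)C)C(C)C)cc1
F3 | step 10 | 1-[(2S)-2-(2-hydroxypropan-2-yl)-6-methoxy-4-(triisopropylsilyloxy)-2,3-dihydrobenzofuran-7-yl]-2-(phenylselanyl)-3-[4-(triisopropylsilyloxy)phenyl]propan-1-one, both epimers at the selenium-bearing carbon | COc1cc(O[Si](C(C)C)(C(C)C)C(C)C)c2c(c1C(=O)C([Se]c1ccccc1)Cc1ccc(O[Si](C(C)C)(C(C)C)C(C)C)cc1)O[C@H](C(C)(C)O)C2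
F4 | step 10 | (E)-1-[(2S)-2-(2-hydroxypropan-2-yl)-6-methoxy-4-(triisopropylsilyloxy)-2,3-dihydrobenzofuran-7-yl]-3-[4-(triisopropylsilyloxy)phenyl]prop-2-en-1-one | COc1cc(O[Si](C(C)C)(C(C)C)C(C)C)c2c(c1C(=O)/C=C/c1ccc(O[Si](C(C)C)(C(C)C)C(C)C)cc1)O[C@H](C(C)(C)O)C2
F5 | step 5 | 2-{2-hydroxy-4-methoxy-6-(triisopropylsilyloxy)-3-[3-(4-(triisopropylsilyloxy)phenyl)propanoyl]phenyl}acetaldehyde | COc1cc(O[Si](C(C)C)(C(C)C)C(C)C)c(CC=O)c(O)c1C(=O)CCc1ccc(O[Si](C(C)C)(C(C)C)C(C)C)cc1
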